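**Retrosynthetic overview**
- Target ⇐ (2S)-5,7-bis(silyloxy)-6-geranylflavanone ⇐ its C4 spiro-dithiane (desilylation, then dithiane hydrolysis).
- The pyranone ring is the only ring made (ring A and the phenyl ring are bought). It is closed last at O1–C2 by an intramolecular Mitsunobu displacement that inverts an (R)-benzylic alcohol.
- That alcohol ⇐ C3–C4 bond from the dianion of a salicylaldehyde dithiane and (S)-styrene oxide, the only source of chirality.
- The salicylaldehyde ⇐ tandem aromatic Claisen/Cope rearrangement of a 2-O-geranyl ether. The C6–C1'' bond forms para to the phenol that is released; this phenol later becomes O1, which fixes 6- over 8-geranyl.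
- Geranyl ether ⇐ 2,4,6-trihydroxybenzaldehyde (as its bis-silyl ether) + geraniol.

Abbreviations: TIPS = triisopropylsilyl; geranyl = (2E)-3,7-dimethylocta-2,6-dien-1-yl.

Assumption: 2,4,6-trihydroxybenzaldehyde, geraniol and (S)-styrene oxide are bought. The transient dienones 5 and 6 are racemic and drawn as one enantiomer; their stereocentres vanish on aromatisation. TIPS ethers protect O5/O7 because they tolerate thiol/Lewis acid, n-BuLi and Mitsunobu conditions and leave under buffered fluoride.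

**Step 1**
Reactants: 1 2,4,6-trihydroxybenzaldehyde
Product: 2 2-hydroxy-4,6-bis(triisopropylsilyloxy)benzaldehyde
Conditions: TIPSCl (2.1 equiv), imidazole, DMF, 0 °C → rt
Reagents that add atoms: triisopropylsilyl chloride, CC(C)[Si](Cl)(C(C)C)C(C)C
Why: Selective phenol silylation: the 4-OH and one ortho-OH react, while the last ortho-OH is held back by its hydrogen bond to the formyl group.

**Step 2**
Reactants: 2 2-hydroxy-4,6-bis(triisopropylsilyloxy)benzaldehyde; 3 geraniol
Product: 4 2-(geranyloxy)-4,6-bis(triisopropylsilyloxy)benzaldehyde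
Conditions: PPh3, DIAD, THF, 0 °C → rt
Reagents that add atoms: none
Why: Mitsunobu etherification of the acidic chelated phenol with a primary allylic alcohol proceeds by SN2 at C1 under neutral conditions, so the E-alkene and the aryl silyl ethers are untouched.

**Step 3**
Reactants: 4 2-(geranyloxy)-4,6-bis(triisopropylsilyloxy)benzaldehyde
Product: 7 3-geranyl-6-hydroxy-2,4-bis(triisopropylsilyloxy)benzaldehyde, via ortho-dienone 5 (not isolated), via para-dienone 6 (not isolated)
Conditions: PhNEt2, 195 °C, Ar, 3 h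
Reagents that add atoms: none
Why: Tandem aromatic Claisen/Cope (two [3,3] shifts): the crowded ortho-dienone passes the allyl unit on to the only para carbon and aromatises; two chair transition states with the homoprenyl chain equatorial regenerate the E-geranyl group, and the silylated flanking oxygens prevent chroman formation.

**Step 4**
Reactants: 7 3-geranyl-6-hydroxy-2,4-bis(triisopropylsilyloxy)benzaldehyde
Product: 8 2-(1,3-dithian-2-yl)-4-geranyl-3,5-bis(triisopropylsilyloxy)phenol
Conditions: HS(CH2)3SH (1.2 equiv), BF3·OEt2 (0.3 equiv), CH2Cl2, −20 → 0 °C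
Reagents that add atoms: propane-1,3-dithiol, SCCCS
Why: Lewis-acid thioacetalisation of the aldehyde goes through a thionium ion stabilised by the electron-rich ring; aryl TIPS ethers and isolated trisubstituted alkenes tolerate catalytic BF3 at low temperature.

**Step 5**
Reactants: 8 2-(1,3-dithian-2-yl)-4-geranyl-3,5-bis(triisopropylsilyloxy)phenol; 9 (S)-styrene oxide
Product: 11 2-{2-[(2R)-2-hydroxy-2-phenylethyl]-1,3-dithian-2-yl}-4-geranyl-3,5-bis(triisopropylsilyloxy)phenol, via dilithio dianion 10 (not isolated)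
Conditions: n-BuLi (2.2 equiv), THF, −78 → −20 °C; then 9, −20 °C → rt; H2O
Reagents that add atoms: none
Why: Corey–Seebach umpolung: the O,C-dianion opens the epoxide by SN2 at the unsubstituted CH2, so the bought stereocentre is not touched and (S)-epoxide gives the (R)-carbinol (the descriptor changes only because the CIP priorities change).

**Step 6**
Reactants: 11 2-{2-[(2R)-2-hydroxy-2-phenylethyl]-1,3-dithian-2-yl}-4-geranyl-3,5-bis(triisopropylsilyloxy)phenol
Product: 12 (2S)-6-geranyl-2-phenyl-5,7-bis(triisopropylsilyloxy)-2,3-dihydrospiro[chromene-4,2'-[1,3]dithiane]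
Conditions: PPh3, DIAD, THF (0.02 M), 0 °C → rt
Reagents that add atoms: none
Why: Intramolecular Mitsunobu etherification: the only free phenol displaces the activated benzylic alcohol by SN2 with inversion, so the (R)-carbinol gives the (2S) centre, and the dithiane mask rules out β-elimination to a chalcone.

**Step 7**
Reactants: 12 (2S)-6-geranyl-2-phenyl-5,7-bis(triisopropylsilyloxy)-2,3-dihydrospiro[chromene-4,2'-[1,3]dithiane]
Product: 13 (2S)-6-geranyl-2-phenyl-5,7-bis(triisopropylsilyloxy)-2,3-dihydro-4H-chromen-4-one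
Conditions: MeI (excess), CaCO3, MeCN/H2O (9:1), 45 °C
Reagents that add atoms: water, O
Why: Alkylative dithiane hydrolysis (S-methylation, then water attack on the aryl-stabilised thionium ion) is non-oxidising and near neutral, so the alkenes, silyl ethers and C2 stereocentre survive.

**Step 8**
Reactants: 13 (2S)-6-geranyl-2-phenyl-5,7-bis(triisopropylsilyloxy)-2,3-dihydro-4H-chromen-4-one
Product: 14 (2S)-6-geranyl-5,7-dihydroxy-2-phenyl-2,3-dihydro-4H-chromen-4-one
Conditions: TBAF, AcOH (1:1), THF, 0 °C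
Reagents that add atoms: none
Why: Fluoride desilylation buffered with acetic acid frees both phenols without a basic phenoxide or enolate that could open the flavanone to a chalcone, so C2 is not racemised.

**Compound list**
1 | 2,4,6-trihydroxybenzaldehyde | O=Cc1c(O)cc(O)cc1O | starting material
2 | 2-hydroxy-4,6-bis(triisopropylsilyloxy)benzaldehyde | O=Cc1c(O)cc(O[Si](C(C)C)(C(C)C)C(C)C)cc1O[Si](C(C)C)(C(C)C)C(C)C | intermediate
3 | geraniol, (2E)-3,7-dimethylocta-2,6-dien-1-ol | CC(C)=CCC/C(C)=C/CO | starting material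
4 | 2-(geranyloxy)-4,6-bis(triisopropylsilyloxy)benzaldehyde | O=Cc1c(OC/C=C(\C)CCC=C(C)C)cc(O[Si](C(C)C)(C(C)C)C(C)C)cc1O[Si](C(C)C)(C(C)C)C(C)C | intermediate
5 | ortho-dienone, (5R*)-5-[(3R*)-3,7-dimethylocta-1,6-dien-3-yl]-6-oxo-2,4-bis(triisopropylsilyloxy)cyclohexa-1,3-diene-1-carbaldehyde (racemic, R,R drawn) | O=CC1=C(O[Si](C(C)C)(C(C)C)C(C)C)C=C(O[Si](C(C)C)(C(C)C)C(C)C)[C@@H]([C@@](C)(C=C)CCC=C(C)C)C1=O | intermediate
6 | para-dienone, (3S*)-3-geranyl-6-oxo-2,4-bis(triisopropylsilyloxy)cyclohexa-1,4-diene-1-carbaldehyde (racemic, S drawn) | O=CC1=C(O[Si](C(C)C)(C(C)C)C(C)C)[C@@H](C/C=C(\C)CCC=C(C)C)C(O[Si](C(C)C)(C(C)C)C(C)C)=CC1=O | intermediate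
7 | 3-geranyl-6-hydroxy-2,4-bis(triisopropylsilyloxy)benzaldehyde | O=Cc1c(O)cc(O[Si](C(C)C)(C(C)C)C(C)C)c(C/C=C(\C)CCC=C(C)C)c1O[Si](C(C)C)(C(C)C)C(C)C | intermediate
8 | 2-(1,3-dithian-2-yl)-4-geranyl-3,5-bis(triisopropylsilyloxy)phenol | Oc1cc(O[Si](C(C)C)(C(C)C)C(C)C)c(C/C=C(\C)CCC=C(C)C)c(O[Si](C(C)C)(C(C)C)C(C)C)c1C1SCCCS1 | intermediate
9 | (S)-styrene oxide, (2S)-2-phenyloxirane | C1[C@@H](O1)c2ccccc2 | starting material
10 | dilithio dianion of 8 (lithium phenoxide, 2-lithio-1,3-dithiane) | [Li]Oc1cc(O[Si](C(C)C)(C(C)C)C(C)C)c(C/C=C(\C)CCC=C(C)C)c(O[Si](C(C)C)(C(C)C)C(C)C)c1C1([Li])SCCCS1 | intermediate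
11 | 2-{2-[(2R)-2-hydroxy-2-phenylethyl]-1,3-dithian-2-yl}-4-geranyl-3,5-bis(triisopropylsilyloxy)phenol | Oc1cc(O[Si](C(C)C)(C(C)C)C(C)C)c(C/C=C(\C)CCC=C(C)C)c(O[Si](C(C)C)(C(C)C)C(C)C)c1C1(C[C@@H](O)c2ccccc2)SCCCS1 | intermediate
12 | (2S)-6-geranyl-2-phenyl-5,7-bis(triisopropylsilyloxy)-2,3-dihydrospiro[chromene-4,2'-[1,3]dithiane] | CC(C)=CCC/C(C)=C/Cc1c(O[Si](C(C)C)(C(C)C)C(C)C)cc2c(c1O[Si](C(C)C)(C(C)C)C(C)C)C1(SCCCS1)C[C@@H](c1ccccc1)O2 | intermediate
13 | (2S)-6-geranyl-2-phenyl-5,7-bis(triisopropylsilyloxy)-2,3-dihydro-4H-chromen-4-one | CC(C)=CCC/C(C)=C/Cc1c(O[Si](C(C)C)(C(C)C)C(C)C)cc2c(c1O[Si](C(C)C)(C(C)C)C(C)C)C(=O)C[C@@H](c1ccccc1)O2 | intermediate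
14 | (2S)-6-geranyl-5,7-dihydroxy-2-phenyl-2,3-dihydro-4H-chromen-4-one (6-geranylpinocembrin, CNP0201748.1) | CC(C)=CCC/C(C)=C/Cc1c(O)cc2c(c1O)C(=O)C[C@@H](c1ccccc1)O2 | target

**Step count**
Total steps: 8. Longest linear sequence: 8 (1 → 14).

**Three steps most likely to fail**

Step 3 (tandem Claisen/Cope). Dienone 5 may tautomerise to the ortho "reverse-geranyl" phenol instead of undergoing the Cope shift, and a boat transition state would leak the Z (neryl) isomer. The fallback makes the aryl–geranyl bond by Friedel–Crafts alkylation before the formyl group exists; it sets out from geraniol 3 and comes back at 7. Geraniol 3 and phloroglucinol F1 are condensed with a mild acid (p-TsOH, dioxane, rt), where attack at C1 of the allyl cation keeps the E geometry, to give 2-geranylbenzene-1,3,5-triol F2. Exhaustive silylation (TIPSOTf, 2,6-lutidine, CH2Cl2) gives 2-geranyl-1,3,5-tris(triisopropylsilyloxy)benzene F3. One equivalent of TBAF at −78 °C removes the only silyl group not flanked by the side chain and gives 4-geranyl-3,5-bis(triisopropylsilyloxy)phenol F4. Ortho-formylation (MgCl2, Et3N, paraformaldehyde, MeCN, reflux), for which both ortho positions are equivalent, then delivers 7.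

Step 5 (dianion formation and epoxide opening). The second deprotonation of the crowded, electron-rich dithiane may be incomplete, or the hindered anion may open the epoxide sluggishly. The fallback reverses the order of bond formation; it sets out from 8 and comes back at 12. Intermolecular Mitsunobu etherification (PPh3, DIAD, THF) of phenol 8 with (S)-2-chloro-1-phenylethanol F5 gives, with inversion, 2-{2-[(1R)-2-chloro-1-phenylethoxy]-5-geranyl-4,6-bis(triisopropylsilyloxy)phenyl}-1,3-dithiane F6. This has no free OH, so one equivalent of n-BuLi (THF, −78 → 0 °C) lithiates the dithiane, which closes the ring by 6-exo-tet SN2 at CH2Cl to give 12.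

Step 7 (hydrolysis of the spiro-dithiane). The dithiane in 12 is shielded by the peri 5-silyloxy group, and oxidative or mercury-based alternatives would attack the alkenes. The fallback unmasks the ketone before ring closure; it sets out from 11 and comes back at 13. Treating 11 with MeI/CaCO3 in aqueous MeCN gives the open-chain (3R)-1-[3-geranyl-6-hydroxy-2,4-bis(triisopropylsilyloxy)phenyl]-3-hydroxy-3-phenylpropan-1-one F7. Mitsunobu cyclisation of this (PPh3, DIAD, THF, 0 °C) with inversion gives 13 directly; the risk moved to this step is dehydration to the chalcone.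

**Further compounds**
F1 | step 3 | phloroglucinol (benzene-1,3,5-triol) | Oc1cc(O)cc(O)c1
F2 | step 3 | 2-geranylbenzene-1,3,5-triol | CC(C)=CCC/C(C)=C/Cc1c(O)cc(O)cc1O
F3 | step 3 | 2-geranyl-1,3,5-tris(triisopropylsilyloxy)benzene | CC(C)=CCC/C(C)=C/Cc1c(O[Si](C(C)C)(C(C)C)C(C)C)cc(O[Si](C(C)C)(C(C)C)C(C)C)cc1O[Si](C(C)C)(C(C)C)C(C)C
F4 | step 3 | 4-geranyl-3,5-bis(triisopropylsilyloxy)phenol | CC(C)=CCC/C(C)=C/Cc1c(O[Si](C(C)C)(C(C)C)C(C)C)cc(O)cc1O[Si](C(C)C)(C(C)C)C(C)C
F5 | step 5 | (S)-2-chloro-1-phenylethanol | ClC[C@@H](O)c1ccccc1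
F6 | step 5 | 2-{2-[(1R)-2-chloro-1-phenylethoxy]-5-geranyl-4,6-bis(triisopropylsilyloxy)phenyl}-1,3-dithiane | ClC[C@@H](c1ccccc1)Oc1cc(O[Si](C(C)C)(C(C)C)C(C)C)c(C/C=C(\C)CCC=C(C)C)c(O[Si](C(C)C)(C(C)C)C(C)C)c1C1SCCCS1
F7 | step 7 | (3R)-1-[3-geranyl-6-hydroxy-2,4-bis(triisopropylsilyloxy)phenyl]-3-hydroxy-3-phenylpropan-1-one | Oc1cc(O[Si](C(C)C)(C(C)C)C(C)C)c(C/C=C(\C)CCC=C(C)C)c(O[Si](C(C)C)(C(C)C)C(C)C)c1C(=O)C[C@@H](O)c1ccccc1
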